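One question is put to the grey flask, followed so far: the course of target at 3 times up to 3.0 h, with the amber run beside it.

| flask | substrate | reagent | remark | time |
|---|---|---|---|---|
| grey | 0.010 M | 1.3 equiv | the very flask that is asked about, followed so far |  |
| amber | 0.0050 M | 1.3 equiv | run made earlier |  |
| flask | 0.010 M | 1.30 equiv |  | 3.0 h |

| run | time / min | target / % | substrate / % |
|---|---|---|---|
| grey | 3.00 | 22.5 | 48.7 |
| grey | 10.0 | 37.1 | 27.1 |
| grey | 15.0 | 42.9 | 22.6 |
| grey | 25.0 | 50.6 | 18.7 |
| grey | 40.0 | 60.0 | 17.1 |
| amber | 6.00 | 22.8 | 53.3 |
| amber | 20.0 | 37.2 | 35.5 |
| amber | 30.0 | 42.3 | 33.5 |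
| amber | 50.0 | 51.8 | 25.6 |
| amber | 80.0 | 58.6 | 21.9 |

(readings scatter by 1 percentage point)

- amount of target in percent of the substrate charged, at 20 min, 1.0 h and 3.0 h

What do the two runs share? The equivalents, 1.3 equiv, which makes substrate the limiting reagent in both. Amber has half the grey concentration, and it was read at twice the grey times. Paired that way, the target columns coincide: 42.9 % in grey at 15.0 min, 42.3 % in amber at 30.0 min. The widest gap, 1.4 percentage points in the last pair, is comparable to a scatter of 1 point per reading.

Which concentration sets the order? The starting concentration of substrate. With equivalents fixed, reagent scales with it, so in an overall second-order step the fraction of the charge converted per minute is proportional to it. The fraction of target should then follow concentration times time. At 20 min the grey flask has 40.0 min of amber time, meaning starting concentration times time, divided by the amber concentration.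

But free substrate does not pair: 17.1 % in grey at 40.0 min, 21.9 % in amber at 80.0 min. Does that sink the rule? For the substrate column, yes; the target column still pairs. Substrate and target together fall short of the charge by 22.9 % in that grey reading and by 19.5 % in that amber one, so something holds substrate in a form not read as free. I carry the rule for the target column and leave substrate out.

What do I commit to? Amber interpolated at that amber time gives 47.1 %. Later points lie beyond the last reading of either run, so my own reckoning stops here.

The forecast says 47 %, 67 % and 85 %. It interpolates the first and takes the others from a second-order fit, trimming the last because “the late rate appears to sag”.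

The flask gives 46.9 %, 67.3 % and 86.4 %.

    substrate + reagent ⇌ target (K = 68.0 M⁻¹, k = 0.160 M⁻¹ s⁻¹)
    substrate + reagent ⇌ isomer of the product (K = 170 M⁻¹, k = 0.0750 M⁻¹ s⁻¹)
    substrate + target ⇌ idle adduct, settled at all times (K = 1500 M⁻¹)
    crystals ⇌ target, rate k4*(cs4 - [target]) while solid is left; crystals form when [target] > cs4 (solubility = 0.110 mM, k = 0.00920 s⁻¹)

At 3.00 h the crystals hold 84.0 % of the charge, counted within that target, and the flask stands at 360 min of amber time. The same flask stopped early, at 1.50 h, has half of that exposure, 180 min of amber time, with target at 75.2 %.

The data stem from a simulated flask with made-up constants; scatter was added.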